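## Structural features

The target is the palmitate of (−)-loliolide, a 5,6,7,7a-tetrahydrobenzofuran-2(4H)-one. A cyclohexane ring (C3a, C4, C5, C6, C7, C7a) and a butenolide (O1, C2, C3, C3a, C7a) share the C3a–C7a bond, and the C3=C3a double bond is exocyclic to the carbocycle. C4 carries a gem-dimethyl group. C7a is a quaternary stereocentre (R) bearing a methyl group and the lactone oxygen, and C6 is a secondary stereocentre (S) bearing the palmitoyloxy group. The two stereocentres stand 1,3 to each other across C7, with the two oxygen atoms trans on the ring. Three groups are fragile: the palmitate (enolisable and open to nucleophiles, so strong base and hydroxide are excluded once it is in place), the tertiary C7a–O1 lactone bond (ionisable by strong acid), and the butenolide (a Michael acceptor). The difficulty is twofold: the absolute configuration of the methyl-bearing tertiary carbinol C7a in a trans 1,3 relation to C6, and the C3–C3a bond, which must be made at a carbon lying between the fully substituted C4 and C7a. The key step uses the fact that, one oxidation level below the target, C3a is a ring methylene β to the C7a oxygen. An acyl carbenoid carried on O1 then reaches a C3a–H bond through a five-membered transition state, and the rest of the pattern (methyl and oxygen on C7a, oxygen on C6, gem-dimethyl on C4) is that of isophorone oxygenated at its β-carbon.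

## Logic of the disconnections

**17 ⇒ 14.** The C3=C3a π bond is saturated and a carboxyl group is placed on C3. This turns C3 into the sp3 carbon of a malonic acid derivative, the retron of a malonate carbenoid. The forward step must couple loss of CO2 with introduction of the double bond without a strong base, because the palmitate is enolisable: bromination at the malonic carbon, decarboxylation, then elimination of HBr with H3a.

**14 ⇒ 13.** The O–CH2CCl3 ester bond is cut. The second carboxyl must be masked through diazo transfer and the carbenoid step, and unmasked without base, acid or nucleophile at the palmitate and the tertiary lactone; reductive cleavage with Zn meets this. An allyl ester was rejected for two reasons. It would put a C=C bond within reach of the carbenoid, and intramolecular cyclopropanation is the usual course of allyl diazo esters. An allyl malonate with a C3–H is also a poor substrate for palladium-catalysed decarboxylation–dehydrogenation, since the acidic C3–H is allylated or the palladium enolate protonated.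

**13 ⇒ 12 (key cut).** The C3–C3a bond is cut and the γ-lactone ring opened. The bicycle becomes a monocyclic cyclohexane in which both stereocentres are already in place and C3a is an unfunctionalised CH2. The forward step must select the C3a methylene over the C7 methylene and the C7a methyl group, and the spectator ester must offer neither a π bond nor a C–H bond in 1,5 relation to the carbenoid.

**12 ⇒ 11.** The C3=N2 bond is cut (diazo transfer to a malonate CH2). The forward step needs only an amine base, which the palmitate tolerates.

**11 ⇒ 7 + 10, and 10 ⇒ 8 + 9.** The O1–C2 acyl bond is cut, which separates the ring from the three-carbon acyl unit. The forward step must acylate a hindered axial tertiary alcohol, which calls for a ketene-type acylating species. 10 comes in one step from 8 and 9 by cutting its ester C–O bond.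

**7 ⇒ 5 + 6.** The C6–O acyl bond is cut. The forward step must distinguish the secondary from the tertiary hydroxyl, which sterics ensure. Installing the palmitate this early also makes it the group that deactivates C7 in the key step.

**5 ⇒ 4.** The C6–H bond is cut (hydride addition). The forward step must deliver hydride to the carbonyl face on which the C7a hydroxyl stands, so that the diol is trans.

**4 ⇒ 1 + 2 (via 3).** The C7a–O bond is traced through a C7a–B bond to conjugate addition of boron. This reduces the problem to a commercial enone. The forward step must select one enantioface of a hindered β,β-disubstituted enone and oxidise the C–B bond without retro-aldol cleavage.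

## Other disconnections considered

**Alternative 1:** The cut removes three bonds at once (C3a–C7a, C3–C2, C2–O1) and leads to the acyclic ynone A1, a methyl ketone tethered through four atoms to a terminal alkyne on the gem-dimethyl carbon. Forward, A1 and CO at a low-valent carbonyl complex (Mo(CO)6 with DMSO, or catalytic Ru3(CO)12 under CO) would form an oxametallacyclopentene from the C=O and C≡C units, insert CO and reductively eliminate to the silyl ether A2.
- In its favour: both rings and the C3=C3a bond arise in one operation at the final oxidation level, where the chosen plan needs the insertion and two further steps. No diazo compound is handled. On both points the alternative is the better plan.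
- Against it here: the carbonyl partner is a ketone and the new carbocycle is six-membered, both the less favourable cases of this cyclocarbonylation. C7a is created in the key step and must be induced 1,3 by the C6 silyloxy group across a forming ring, whereas the chosen plan fixes C7a by a catalyst before any ring closes. A2 has C6 in the configuration opposite to the target, so desilylation and a Mitsunobu esterification with palmitic acid must follow. A1 itself needs an asymmetric synthesis.
- Comparison: in length the two plans are about equal. Mechanistically the selectivity problem moves from site selectivity (chosen plan) to diastereofacial selectivity at a ketone (alternative). The chosen plan is preferred because its stereocontrol is ring-bound and reagent-directed.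

**Alternative 2:** The cut is the C4–C3a bond, which opens the carbocycle to the acyclic enynoate A3. A3 already has both stereocentres, the palmitate, a 1,1-disubstituted alkene (future C4) and an ynoate (C3a≡C3). Forward, the iron hydride from Fe(acac)3 and PhSiH3 transfers a hydrogen atom to the terminal CH2, the tertiary C4 radical adds 6-exo-dig to C3a (the β-carbon of the ynoate), and the vinyl radical is reduced to the alkylidene acetate A4. The Z isomer of A4 has the ester next to the tertiary hydroxyl and should lactonise to 17.
- In its favour: the bond between quaternary C4 and C3a is made by a radical addition that is little affected by steric compression, whereas the chosen plan must insert into a C–H bond on that same crowded carbon. The key step gives the target's oxidation level, so only lactonisation follows. No diazo compound is involved. On all three points the alternative is the better plan.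
- Against it here: the two stereocentres of A3 must be set in an open chain, and a tertiary propargylic carbinol in a 1,3-anti relation to C6 is much harder to control there than on a ring. The geometry of the vinyl radical reduction decides whether lactonisation is possible; the E isomer would need a separate isomerisation. 6-exo-dig closure is slower than the 5-exo case, so premature reduction of the radical or hydrometalation of the ynoate may compete.
- Comparison: equal in total length, better in the end game, weaker in the reliability with which C6 and C7a are set.

**Alternative 3:** The cut is the O1–C7a bond, traced back to the achiral dienone acid A5, which would come from oxidative dearomatisation of a para-(carboxymethyl)phenol in methanol. Forward, a chiral bifunctional catalyst (tertiary amine–thiourea or squaramide type) would deliver the carboxylate to one of the two enantiotopic β-carbons of the cross-conjugated dienone. This closes the cis-fused γ-lactone A6 by 5-exo-trig oxa-Michael addition and sets C7a and C3a together.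
- In its favour: flat, inexpensive aromatic starting material and a catalytic asymmetric step without metal carbenoids or diazo compounds, which is better than the chosen plan in safety and material cost. The absolute configuration at C7a comes from a catalyst, in which it is the equal of the chosen plan.
- Against it here: A6 is far from the target. It still needs a methyl conjugate addition to build the C4 gem-dimethyl group next to the fully substituted C3a, β-elimination of methanol to form C3=C3a, a 1,3-diastereoselective reduction of the C6 ketone, and palmitoylation. Oxa-Michael addition of a weakly nucleophilic carboxylate to a β,β-disubstituted enone is reversible, so the enantiomeric purity of A6 may erode in the basic steps that follow. C6 is set last and by substrate control.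
- Comparison: not shorter (key step plus four or five further steps after preparing A5). Its advantages lie in materials and safety, not in length or stereochemical security.

Key step: step 7

Assumption: the bisphosphine antipode that delivers boron to the Si face of C3 of 1 is identified in a pilot run; 10 is prepared (step 4) because its commercial supply is uncertain.

## Route

Step 1
Reactants: 1 isophorone (3,5,5-trimethylcyclohex-2-en-1-one); 2 bis(pinacolato)diboron
Product: 4 (S)-3-hydroxy-3,5,5-trimethylcyclohexan-1-one, via (R)-3-boryl ketone 3 (not isolated)
Conditions: CuCl (5 mol %), chiral Josiphos-type bisphosphine (6 mol %), NaOtBu (10 mol %), MeOH (2 equiv), THF, rt; then NaBO3·4H2O, THF/H2O, rt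
Reagents that add atoms: sodium perborate tetrahydrate (the hydroxyl oxygen), O.O.O.O.[Na+].[O-]OB=O
Why: Copper-catalysed enantioselective conjugate borylation of a β,β-disubstituted cyclic enone; the bisphosphine–copper boryl complex adds boron to the Si face of C3 and MeOH protonates the copper enolate. Perborate then oxidises the C–B bond with retention under nearly neutral conditions, so the tertiary β-hydroxy ketone is not exposed to retro-aldol cleavage or dehydration.

Step 2
Reactants: 4 (S)-3-hydroxy-3,5,5-trimethylcyclohexan-1-one
Product: 5 (1S,3S)-1,5,5-trimethylcyclohexane-1,3-diol (trans diol)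
Conditions: Me4NBH(OAc)3 (5 equiv), MeCN/AcOH (1:1), −35 → −20 °C
Reagents that add atoms: none
Why: Evans–Saksena hydroxyl-directed reduction: the axial tertiary hydroxyl exchanges an acetate on boron and delivers hydride intramolecularly to the carbonyl face it occupies, so the new hydroxyl appears on the opposite face (trans-1,3-diol, new centre S). The free reagent does not reduce ketones under these conditions, which suppresses the undirected path to the cis isomer.

Step 3
Reactants: 5 (1S,3S)-1,5,5-trimethylcyclohexane-1,3-diol; 6 palmitoyl chloride
Product: 7 (1S,3S)-3-hydroxy-3,5,5-trimethylcyclohexyl palmitate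
Conditions: pyridine (2 equiv), DMAP (5 mol %), CH2Cl2, 0 °C
Reagents that add atoms: none
Why: Chemoselective O-acylation: the equatorial secondary hydroxyl reacts with the acid chloride while the hindered axial tertiary hydroxyl does not; no stereocentre is touched.

Step 4
Reactants: 8 Meldrum's acid (2,2-dimethyl-1,3-dioxane-4,6-dione); 9 2,2,2-trichloroethanol
Product: 10 3-oxo-3-(2,2,2-trichloroethoxy)propanoic acid (mono-2,2,2-trichloroethyl malonate)
Conditions: PhMe, 100 °C
Reagents that add atoms: none
Why: Alcoholysis of Meldrum's acid (ring opening with loss of acetone) is the standard one-step route to malonic half esters.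

Step 5
Reactants: 7 (1S,3S)-3-hydroxy-3,5,5-trimethylcyclohexyl palmitate; 10 3-oxo-3-(2,2,2-trichloroethoxy)propanoic acid
Product: 11 2,2,2-trichloroethyl (1S,3S)-1,5,5-trimethyl-3-(palmitoyloxy)cyclohexyl malonate
Conditions: DCC, DMAP (10 mol %), CH2Cl2, 0 °C → rt
Reagents that add atoms: none
Why: Steglich-type esterification; with DCC a malonic half ester passes through its O-acylisourea to the (alkoxycarbonyl)ketene, which acylates even hindered tertiary alcohols. The C–O bond of the carbinol is not broken, so C7a keeps its configuration.

Step 6
Reactants: 11 2,2,2-trichloroethyl (1S,3S)-1,5,5-trimethyl-3-(palmitoyloxy)cyclohexyl malonate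
Product: 12 2,2,2-trichloroethyl (1S,3S)-1,5,5-trimethyl-3-(palmitoyloxy)cyclohexyl 2-diazomalonate
Conditions: 4-AcNHC6H4SO2N3, Et3N, MeCN, 0 °C → rt
Reagents that add atoms: 4-acetamidobenzenesulfonyl azide, CC(=O)Nc1ccc(cc1)S(=O)(=O)N=[N+]=[N-]
Why: Regitz diazo transfer to the doubly activated malonate CH2; the amine base is too weak to touch the palmitate α-hydrogens or either ester.

Step 7
Reactants: 12 2,2,2-trichloroethyl (1S,3S)-1,5,5-trimethyl-3-(palmitoyloxy)cyclohexyl 2-diazomalonate
Product: 13 2,2,2-trichloroethyl (3aS,6S,7aR)-4,4,7a-trimethyl-2-oxo-6-(palmitoyloxy)octahydrobenzofuran-3-carboxylate (C3 epimers)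
Conditions: Rh2(NHCOCH3)4 (dirhodium tetraacetamidate, 1 mol %), ClCH2CH2Cl, 83 °C, slow addition of 12
Reagents that add atoms: none
Why: The closest known reaction type is the dirhodium-catalysed intramolecular 1,5 C–H insertion of tertiary-alkyl diazomalonates and diazoacetoacetates to γ-lactones. Loss of N2 from 12 gives an electrophilic dirhodium carbenoid at C3, which inserts into the equatorial C3a–H bond through a concerted, asynchronous three-centre transition state with hydride-like transfer, forming C3–C3a. The γ-lactone closes in the 1,5 mode through a five-membered transition state (ring atoms C3, C2, O1, C7a, C3a). The new stereocentre C3a is controlled by C7a: the tether hangs from the axial C7a oxygen, reaches only the gauche equatorial hydrogen of C3a and inserts with retention, so the ring fusion can only be cis (3aS); C3 forms as an epimer mixture and is erased later. The step needs site selectivity, and the substrate secures it: C7a has no hydrogen (no β-lactone path), the C7 methylene is deactivated inductively by the C6 palmitoyloxy group, and the C7a methyl offers only primary C–H bonds. The acetamidate ligands make the carbenoid less electrophilic and therefore more discriminating, which reinforces this order. The trichloroethyl ester has neither a π bond nor a C–H bond in 1,5 relation to the carbenoid and stays a spectator. Slow addition keeps the diazo concentration low and suppresses carbene dimerisation.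

Step 8
Reactants: 13 2,2,2-trichloroethyl (3aS,6S,7aR)-4,4,7a-trimethyl-2-oxo-6-(palmitoyloxy)octahydrobenzofuran-3-carboxylate
Product: 14 (3aS,6S,7aR)-4,4,7a-trimethyl-2-oxo-6-(palmitoyloxy)octahydrobenzofuran-3-carboxylic acid (C3 epimers)
Conditions: Zn, AcOH/THF (1:4), 0 °C → rt
Reagents that add atoms: none
Why: Reductive β-elimination of a 2,2,2-trichloroethyl ester with Zn frees the malonic half acid at room temperature without base or nucleophile, so the palmitate, the lactone and the stereocentres are untouched. 14 is used directly because it can lose CO2 on heating.

Step 9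
Reactants: 14 (3aS,6S,7aR)-4,4,7a-trimethyl-2-oxo-6-(palmitoyloxy)octahydrobenzofuran-3-carboxylic acid
Product: 17 (-)-3-O-palmitoylloliolide [(6S,7aR)-4,4,7a-trimethyl-2-oxo-2,4,5,6,7,7a-hexahydrobenzofuran-6-yl palmitate], via bromo acid 15 (not isolated), via bromo lactone 16 (not isolated)
Conditions: NBS (1.05 equiv), ClCH2CH2Cl, 0 °C → rt; 80 °C (−CO2); then DBU (2.5 equiv), rt → 50 °C
Reagents that add atoms: none
Why: Classical three-stage conversion of an α-carboxy γ-lactone into a butenolide: electrophilic bromination at the enolisable malonic C3, thermal decarboxylation of the α-bromo malonic half acid, and dehydrobromination (E2 with the ring-fusion H3a) by a non-nucleophilic amidine that leaves the palmitate intact. The C3a stereocentre is removed as planned and C6 and C7a are not involved, so the product is the (6S,7aR) target.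

## Compound list

1 | isophorone (3,5,5-trimethylcyclohex-2-en-1-one) | CC1=CC(=O)CC(C)(C)C1 | starting material
2 | bis(pinacolato)diboron | CC1(C)OB(OC1(C)C)B1OC(C)(C)C(C)(C)O1 | starting material
3 | (R)-3,5,5-trimethyl-3-(4,4,5,5-tetramethyl-1,3,2-dioxaborolan-2-yl)cyclohexan-1-one | O=C1CC(C)(C)C[C@](C)(B2OC(C)(C)C(C)(C)O2)C1 | intermediate (not isolated)
4 | (S)-3-hydroxy-3,5,5-trimethylcyclohexan-1-one | O=C1CC(C)(C)C[C@](C)(O)C1 | intermediate
5 | (1S,3S)-1,5,5-trimethylcyclohexane-1,3-diol | O[C@H]1CC(C)(C)C[C@](C)(O)C1 | intermediate
6 | palmitoyl chloride | CCCCCCCCCCCCCCCC(=O)Cl | starting material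
7 | (1S,3S)-3-hydroxy-3,5,5-trimethylcyclohexyl palmitate | CCCCCCCCCCCCCCCC(=O)O[C@H]1CC(C)(C)C[C@](C)(O)C1 | intermediate
8 | Meldrum's acid (2,2-dimethyl-1,3-dioxane-4,6-dione) | CC1(C)OC(=O)CC(=O)O1 | starting material
9 | 2,2,2-trichloroethanol | OCC(Cl)(Cl)Cl | starting material
10 | 3-oxo-3-(2,2,2-trichloroethoxy)propanoic acid | OC(=O)CC(=O)OCC(Cl)(Cl)Cl | intermediate
11 | 2,2,2-trichloroethyl (1S,3S)-1,5,5-trimethyl-3-(palmitoyloxy)cyclohexyl malonate | CCCCCCCCCCCCCCCC(=O)O[C@H]1CC(C)(C)C[C@](C)(OC(=O)CC(=O)OCC(Cl)(Cl)Cl)C1 | intermediate
12 | 2,2,2-trichloroethyl (1S,3S)-1,5,5-trimethyl-3-(palmitoyloxy)cyclohexyl 2-diazomalonate | CCCCCCCCCCCCCCCC(=O)O[C@H]1CC(C)(C)C[C@](C)(OC(=O)C(=[N+]=[N-])C(=O)OCC(Cl)(Cl)Cl)C1 | intermediate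
13 | 2,2,2-trichloroethyl (3aS,6S,7aR)-4,4,7a-trimethyl-2-oxo-6-(palmitoyloxy)octahydrobenzofuran-3-carboxylate (C3 epimers) | CCCCCCCCCCCCCCCC(=O)O[C@H]1CC(C)(C)[C@@H]2C(C(=O)OCC(Cl)(Cl)Cl)C(=O)O[C@]2(C)C1 | intermediate
14 | (3aS,6S,7aR)-4,4,7a-trimethyl-2-oxo-6-(palmitoyloxy)octahydrobenzofuran-3-carboxylic acid (C3 epimers) | CCCCCCCCCCCCCCCC(=O)O[C@H]1CC(C)(C)[C@@H]2C(C(=O)O)C(=O)O[C@]2(C)C1 | intermediate
15 | (3aS,6S,7aR)-3-bromo-4,4,7a-trimethyl-2-oxo-6-(palmitoyloxy)octahydrobenzofuran-3-carboxylic acid | CCCCCCCCCCCCCCCC(=O)O[C@H]1CC(C)(C)[C@@H]2C(Br)(C(=O)O)C(=O)O[C@]2(C)C1 | intermediate (not isolated)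
16 | (3aS,6S,7aR)-3-bromo-4,4,7a-trimethyl-2-oxooctahydrobenzofuran-6-yl palmitate (C3 epimers) | CCCCCCCCCCCCCCCC(=O)O[C@H]1CC(C)(C)[C@@H]2C(Br)C(=O)O[C@]2(C)C1 | intermediate (not isolated)
17 | (-)-3-O-palmitoylloliolide | CCCCCCCCCCCCCCCC(=O)O[C@H]1CC(C)(C)C2=CC(=O)O[C@]2(C)C1 | target

## Step count and least certain steps

Total number of steps: 9. Longest linear sequence: 8 steps (1, 2, 3, 5, 6, 7, 8, 9); step 4 is a one-step side branch.

**Step 7 (key step).** The most likely failure is loss of site selectivity or of conversion: insertion into the unhindered primary C–H bonds of the C7a methyl group, or carbene dimerisation. The cause is that the C3a methylene is neopentyl and a diester carbenoid is the least reactive of the acceptor carbenoids. The fallback changes the carbenoid class and the traceless group; it sets out from 7 and returns at 16. 7 is heated with 2,2,6-trimethyl-4H-1,3-dioxin-4-one (xylene, 130 °C; acetylketene acylates hindered tertiary alcohols) to give (1S,3S)-1,5,5-trimethyl-3-(palmitoyloxy)cyclohexyl 3-oxobutanoate F1. Diazo transfer (4-acetamidobenzenesulfonyl azide, Et3N, MeCN) gives (1S,3S)-1,5,5-trimethyl-3-(palmitoyloxy)cyclohexyl 2-diazo-3-oxobutanoate F2. Its more electrophilic keto carbenoid, the class for which tertiary-alkyl esters are best documented under Rh2(NHCOCH3)4, should close (3aS,6S,7aR)-3-acetyl-4,4,7a-trimethyl-2-oxooctahydrobenzofuran-6-yl palmitate F3. NBS brominates this β-keto lactone to (3aS,6S,7aR)-3-acetyl-3-bromo-4,4,7a-trimethyl-2-oxooctahydrobenzofuran-6-yl palmitate F4. Cold methanolic ammonia (−20 °C) then removes the acetyl group by retro-Claisen cleavage to give 16, which DBU converts into 17 as in the last stage of step 9.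

**Step 9.** The most likely failures are ionisation of the tertiary lactone by acid set free during bromination, decarboxylation before bromination (which leads to the saturated lactone), and slow E2 elimination at the hindered ring-fusion hydrogen. The fallback uses radical decarboxylation and a syn elimination; it sets out from 14 and returns at 17. 14 is converted with N-hydroxypyridine-2-thione and DCC into the Barton ester 2-thioxopyridin-1(2H)-yl (3aS,6S,7aR)-4,4,7a-trimethyl-2-oxo-6-(palmitoyloxy)octahydrobenzofuran-3-carboxylate F5. Irradiation with visible light in the presence of PhSeSePh should give, by decarboxylation and trapping of the C3 radical on the convex face, (3aS,6S,7aR)-4,4,7a-trimethyl-2-oxo-3-(phenylselanyl)octahydrobenzofuran-6-yl palmitate F6. H2O2/pyridine oxidises the selenide, and the selenoxide eliminates syn with H3a to 17 at room temperature without added strong base.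

**Step 1.** The most likely failure is low conversion and poor enantiofacial selectivity, because the β-carbon of 1 is already disubstituted and is shielded by the axial C5 methyl group. The fallback replaces boryl addition by epoxidation and reductive opening; it sets out from 1 and returns at 4. Asymmetric nucleophilic epoxidation of 1 with aqueous H2O2 and a cinchona-derived primary amine salt (iminium activation) gives (2S,3S)-2,3-epoxy-3,5,5-trimethylcyclohexan-1-one F7. Reductive cleavage of the Cα–O bond with SmI2 (THF/MeOH, −90 °C) leaves the C3–O bond and its configuration and gives 4.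

**Step 2.** The most likely failure is poor facial selectivity: intramolecular delivery must pass the axial C5 methyl group on the same face, while external hydride prefers the opposite face and gives the cis diol. The fallback puts that inherent preference to use; it sets out from 4 and returns at 7. Reduction of 4 with LiBH(sBu)3 (THF, −78 °C), which attacks anti to the axial substituents, gives the cis diol (1S,3R)-1,5,5-trimethylcyclohexane-1,3-diol F8. Mitsunobu esterification with palmitic acid (PPh3, diisopropyl azodicarboxylate) inverts the secondary carbinol and gives 7 directly.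

## Further compounds

F1 | step 7 | (1S,3S)-1,5,5-trimethyl-3-(palmitoyloxy)cyclohexyl 3-oxobutanoate | CCCCCCCCCCCCCCCC(=O)O[C@H]1CC(C)(C)C[C@](C)(OC(=O)CC(C)=O)C1
F2 | step 7 | (1S,3S)-1,5,5-trimethyl-3-(palmitoyloxy)cyclohexyl 2-diazo-3-oxobutanoate | CCCCCCCCCCCCCCCC(=O)O[C@H]1CC(C)(C)C[C@](C)(OC(=O)C(=[N+]=[N-])C(C)=O)C1
F3 | step 7 | (3aS,6S,7aR)-3-acetyl-4,4,7a-trimethyl-2-oxooctahydrobenzofuran-6-yl palmitate (C3 epimers) | CCCCCCCCCCCCCCCC(=O)O[C@H]1CC(C)(C)[C@@H]2C(C(C)=O)C(=O)O[C@]2(C)C1
F4 | step 7 | (3aS,6S,7aR)-3-acetyl-3-bromo-4,4,7a-trimethyl-2-oxooctahydrobenzofuran-6-yl palmitate | CCCCCCCCCCCCCCCC(=O)O[C@H]1CC(C)(C)[C@@H]2C(Br)(C(C)=O)C(=O)O[C@]2(C)C1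
F5 | step 9 | 2-thioxopyridin-1(2H)-yl (3aS,6S,7aR)-4,4,7a-trimethyl-2-oxo-6-(palmitoyloxy)octahydrobenzofuran-3-carboxylate | CCCCCCCCCCCCCCCC(=O)O[C@H]1CC(C)(C)[C@@H]2C(C(=O)ON3C=CC=CC3=S)C(=O)O[C@]2(C)C1
F6 | step 9 | (3aS,6S,7aR)-4,4,7a-trimethyl-2-oxo-3-(phenylselanyl)octahydrobenzofuran-6-yl palmitate | CCCCCCCCCCCCCCCC(=O)O[C@H]1CC(C)(C)[C@@H]2C([Se]c3ccccc3)C(=O)O[C@]2(C)C1
F7 | step 1 | (2S,3S)-2,3-epoxy-3,5,5-trimethylcyclohexan-1-one | O=C1CC(C)(C)C[C@]2(C)O[C@H]12
F8 | step 2 | (1S,3R)-1,5,5-trimethylcyclohexane-1,3-diol | O[C@@H]1CC(C)(C)C[C@](C)(O)C1
A1 | alternative 1 | (R)-4-(tert-butyldimethylsilyloxy)-6,6-dimethyloct-7-yn-2-one | CC(=O)C[C@H](O[Si](C)(C)C(C)(C)C)CC(C)(C)C#C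
A2 | alternative 1 | (6R,7aR)-6-(tert-butyldimethylsilyloxy)-4,4,7a-trimethyl-5,6,7,7a-tetrahydrobenzofuran-2(4H)-one | CC(C)(C)[Si](C)(C)O[C@@H]1CC(C)(C)C2=CC(=O)O[C@]2(C)C1
A3 | alternative 2 | ethyl (4R,6S)-4-hydroxy-4,8-dimethyl-6-(palmitoyloxy)non-8-en-2-ynoate | CCCCCCCCCCCCCCCC(=O)O[C@@H](CC(C)=C)C[C@@](C)(O)C#CC(=O)OCC
A4 | alternative 2 | ethyl (Z)-2-[(2R,4S)-2-hydroxy-2,6,6-trimethyl-4-(palmitoyloxy)cyclohexylidene]acetate | CCCCCCCCCCCCCCCC(=O)O[C@H]1CC(C)(C)/C(=C/C(=O)OCC)[C@](C)(O)C1
A5 | alternative 3 | 2-(1-methoxy-2,6-dimethyl-4-oxocyclohexa-2,5-dien-1-yl)acetic acid | COC1(CC(=O)O)C(C)=CC(=O)C=C1C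
A6 | alternative 3 | (3aR,7aR)-3a-methoxy-4,7a-dimethyl-3,3a,7,7a-tetrahydrobenzofuran-2,6-dione | O=C1C=C(C)[C@]2(OC)CC(=O)O[C@]2(C)C1
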